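**Retrosynthetic overview**

1. Dinklagin A (18) comes from 17 by removal of the methoxymethyl group on the C7 oxygen.
2. Ring C is opened at the C4–C4a bond and, in the same operation, the prenyl group is taken off C6. Both carbons become C–Br in aryl ether 12, whose C4 is a Weinreb amide tethered through O1–C2–C3. The enabling feature: in ring A, C4a and C6 are the two carbons that are each ortho to one oxygen and para to the other (O1 and the oxygen on C7). They are the 4- and 6-positions of a resorcinol and are identical by symmetry in 4,6-dibromoresorcinol. Once O1 is tied to C2, only the bromide on C4a lies within six atoms of the amide carbon.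
3. O1–C2 is cut to (R)-carbinol 9 and bromophenol 11 (Mitsunobu inversion). Carbinol 9 comes from β-keto ester 7 by asymmetric transfer hydrogenation.
4. Order of ring formation: ring D first (propargyl Claisen cascade on the ether of 4-hydroxyacetophenone); rings A and B are bought as arenes; ring C last.

Key step: step 8

Assumption: 4,6-dibromoresorcinol (10), 3-chloro-3-methylbut-1-yne (2) and prenyl bromide (13) are taken as commercial, and C2 of the target is read as S.

**Route**

Step 1
Reactants: 1 4-hydroxyacetophenone; 2 3-chloro-3-methylbut-1-yne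
Product: 3 1-{4-[(2-methylbut-3-yn-2-yl)oxy]phenyl}ethan-1-one
Conditions: K2CO3, KI (cat.), acetone, reflux
Reagents that add atoms: none
Why: Williamson-type O-alkylation of the phenoxide by the tertiary propargylic chloride is the standard way to aryl 1,1-dimethylpropargyl ethers and forms no stereocentre.

Step 2
Reactants: 3 1-{4-[(2-methylbut-3-yn-2-yl)oxy]phenyl}ethan-1-one
Product: 6 1-(2,2-dimethyl-2H-chromen-6-yl)ethan-1-one, via allenylphenol 4 (not isolated), via ortho-quinone methide 5 (not isolated)
Conditions: PhNEt2, 190 °C
Reagents that add atoms: none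
Why: Thermal aromatic propargyl Claisen rearrangement, enolisation to 4, 1,5-hydrogen shift to 5 and oxa-6π electrocyclisation should build ring D with its gem-dimethyl group; because the acetyl group is para to the oxygen both ortho positions are equivalent, so one chromene results and no stereocentre is formed.

Step 3
Reactants: 6 1-(2,2-dimethyl-2H-chromen-6-yl)ethan-1-one
Product: 7 ethyl 3-(2,2-dimethyl-2H-chromen-6-yl)-3-oxopropanoate
Conditions: NaH, (EtO)2CO, THF, reflux; then aq. HCl
Reagents that add atoms: diethyl carbonate, CCOC(=O)OCC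
Why: Crossed Claisen condensation of the methyl ketone enolate with diethyl carbonate, driven by irreversible deprotonation of the β-keto ester, adds the carbon that becomes C4 and forms no stereocentre.

Step 4
Reactants: 7 ethyl 3-(2,2-dimethyl-2H-chromen-6-yl)-3-oxopropanoate
Product: 8 ethyl (3R)-3-(2,2-dimethyl-2H-chromen-6-yl)-3-hydroxypropanoate
Conditions: RuCl[(R,R)-TsDPEN](p-cymene) (1 mol %), HCO2H/Et3N (5:2 azeotrope), DMF, 40 °C
Reagents that add atoms: none
Why: Noyori–Ikariya asymmetric transfer hydrogenation should reduce only the aryl ketone (ester and ring D alkene are inert to the ruthenium hydride), and with the (R,R)-TsDPEN ligand hydride is expected, by analogy with aryl alkyl ketones reduced through the CH–π-organised six-membered transition state, to add to the face that gives the (R)-carbinol.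

Step 5
Reactants: 8 ethyl (3R)-3-(2,2-dimethyl-2H-chromen-6-yl)-3-hydroxypropanoate
Product: 9 (3R)-3-(2,2-dimethyl-2H-chromen-6-yl)-3-hydroxy-N-methoxy-N-methylpropanamide
Conditions: MeNHOMe·HCl, i-PrMgCl, THF, −20 → 0 °C; then aq. NH4Cl
Reagents that add atoms: N,O-dimethylhydroxylamine hydrochloride, CNOC.Cl
Why: Weinreb amide formation by aminolysis of the ester with the chloromagnesium amide of N,O-dimethylhydroxylamine should proceed at low temperature with the β-hydroxyl held as its magnesium alkoxide, so the carbinol centre is not touched.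

Step 6
Reactants: 10 4,6-dibromoresorcinol (4,6-dibromobenzene-1,3-diol)
Product: 11 2,4-dibromo-5-(methoxymethoxy)phenol
Conditions: 10 (1.5 equiv), NaH (1.0 equiv), MOMCl (1.0 equiv), THF, 0 °C
Reagents that add atoms: chloromethyl methyl ether (MOMCl), COCCl
Why: Williamson O-alkylation of the monophenoxide; since 10 is C2v-symmetric either hydroxyl gives the same product, so there is no regiochemical question and only mono- versus bis-alkylation has to be managed by limiting base and MOMCl.

Step 7
Reactants: 9 (3R)-3-(2,2-dimethyl-2H-chromen-6-yl)-3-hydroxy-N-methoxy-N-methylpropanamide; 11 2,4-dibromo-5-(methoxymethoxy)phenol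
Product: 12 (3S)-3-[2,4-dibromo-5-(methoxymethoxy)phenoxy]-3-(2,2-dimethyl-2H-chromen-6-yl)-N-methoxy-N-methylpropanamide
Conditions: PPh3, DIAD, toluene, −20 °C → rt
Reagents that add atoms: none
Why: Mitsunobu etherification with the acidic bromophenol 11 as pronucleophile should displace the oxyphosphonium group by SN2, so the (R)-carbinol is inverted to the (S)-aryl ether needed at C2; toluene and low temperature are chosen to suppress ionisation of the electron-rich benzylic centre.

Step 8
Reactants: 12 (3S)-3-[2,4-dibromo-5-(methoxymethoxy)phenoxy]-3-(2,2-dimethyl-2H-chromen-6-yl)-N-methoxy-N-methylpropanamide; 13 prenyl bromide (1-bromo-3-methylbut-2-ene)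
Product: 17 (2S)-2-(2,2-dimethyl-2H-chromen-6-yl)-7-(methoxymethoxy)-6-(3-methylbut-2-en-1-yl)-2,3-dihydro-4H-chromen-4-one, via dilithio amide 14 (not isolated), via lithium hemiaminal 15 (not isolated), via prenylated lithium hemiaminal 16 (not isolated)
Conditions: 12 added to t-BuLi (4.1 equiv), THF/Et2O, −95 °C, 0.02 M; CuBr·SMe2 (10 mol %), 13 (1.5 equiv), −78 → −30 °C; AcOH, −78 °C
Reagents that add atoms: none
Why: tert-Butyllithium should exchange both aryl bromides of 12 faster than it adds to or deprotonates the amide, giving 14; the carbanion at C4a, held six atoms from the amide carbon by the O1–C2–C3 tether, adds to the Weinreb carbonyl and forms the C4–C4a bond (chelated tetrahedral alkoxide 15), while the carbanion at C6 cannot reach the amide, survives, is transmetallated by catalytic CuBr·SMe2 and is allylated at the primary carbon of 13 (16), and acetic acid finally collapses the hemiaminal to the C4 ketone. The closest known reaction types are the Parham cyclisation of an aryllithium onto a tethered Weinreb amide (cycloacylation) and the copper-catalysed allylation of an ortho-alkoxy aryllithium. Ring C closes by 6-exo-trig attack of the aryl carbanion on the amide carbonyl. No stereocentre of the product is created: C2 is carried over from step 7 and should stay intact because the ketone remains masked as the non-enolisable lithium hemiaminal until the cold acidic quench (no enolate, hence no retro-oxa-Michael opening), and the transient C4 centre is erased on collapse. The step needs site selectivity between the two carbanions, secured by the tether together with high dilution and inverse addition (intramolecular acylation outruns intermolecular acylation), and SN2 rather than SN2′ allylation, secured by copper catalysis and the hindered tertiary terminus of 13. No regiochemical control on ring A is needed, because both reacting carbons were already marked by bromine in the symmetric diol 10.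

Step 9
Reactants: 17 (2S)-2-(2,2-dimethyl-2H-chromen-6-yl)-7-(methoxymethoxy)-6-(3-methylbut-2-en-1-yl)-2,3-dihydro-4H-chromen-4-one
Product: 18 Dinklagin A, (2S)-2-(2,2-dimethyl-2H-chromen-6-yl)-7-hydroxy-6-(3-methylbut-2-en-1-yl)-2,3-dihydro-4H-chromen-4-one
Conditions: 3 M aq. HCl, MeOH, 40 °C
Reagents that add atoms: none
Why: Acid-catalysed acetal exchange with methanol (methoxymethyl ether cleavage) should release the C7 phenol under conditions in which the prenyl group, the ring D alkene and the C2 centre (not α to the carbonyl, so not enolisable) persist.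

**Compound list**

1 | 4-hydroxyacetophenone | CC(=O)c1ccc(O)cc1 | starting material
2 | 3-chloro-3-methylbut-1-yne | CC(C)(Cl)C#C | starting material
3 | 1-{4-[(2-methylbut-3-yn-2-yl)oxy]phenyl}ethan-1-one | CC(=O)c1ccc(OC(C)(C)C#C)cc1 | intermediate
4 | 1-[4-hydroxy-3-(3-methylbuta-1,2-dien-1-yl)phenyl]ethan-1-one (allenylphenol, not isolated) | CC(=O)c1ccc(O)c(C=C=C(C)C)c1 | intermediate
5 | 4-acetyl-6-(3-methylbut-2-en-1-ylidene)cyclohexa-2,4-dien-1-one (ortho-quinone methide, not isolated) | O=C1C=CC(C(C)=O)=CC1=CC=C(C)C | intermediate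
6 | 1-(2,2-dimethyl-2H-chromen-6-yl)ethan-1-one | CC(=O)c1ccc2c(c1)C=CC(C)(C)O2 | intermediate
7 | ethyl 3-(2,2-dimethyl-2H-chromen-6-yl)-3-oxopropanoate | CCOC(=O)CC(=O)c1ccc2c(c1)C=CC(C)(C)O2 | intermediate
8 | ethyl (3R)-3-(2,2-dimethyl-2H-chromen-6-yl)-3-hydroxypropanoate | O[C@@H](c1ccc2c(c1)C=CC(C)(C)O2)CC(=O)OCC | intermediate
9 | (3R)-3-(2,2-dimethyl-2H-chromen-6-yl)-3-hydroxy-N-methoxy-N-methylpropanamide | O[C@@H](c1ccc2c(c1)C=CC(C)(C)O2)CC(=O)N(C)OC | intermediate
10 | 4,6-dibromoresorcinol (4,6-dibromobenzene-1,3-diol) | Oc1cc(O)c(Br)cc1Br | starting material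
11 | 2,4-dibromo-5-(methoxymethoxy)phenol | COCOc1cc(O)c(Br)cc1Br | intermediate
12 | (3S)-3-[2,4-dibromo-5-(methoxymethoxy)phenoxy]-3-(2,2-dimethyl-2H-chromen-6-yl)-N-methoxy-N-methylpropanamide | COCOc1cc(O[C@H](c2ccc3c(c2)C=CC(C)(C)O3)CC(=O)N(C)OC)c(Br)cc1Br | intermediate
13 | prenyl bromide (1-bromo-3-methylbut-2-ene) | CC(C)=CCBr | starting material
14 | (3S)-3-[2,4-dilithio-5-(methoxymethoxy)phenoxy]-3-(2,2-dimethyl-2H-chromen-6-yl)-N-methoxy-N-methylpropanamide (dilithio amide, not isolated) | [Li]c1cc([Li])c(OCOC)cc1O[C@H](c1ccc2c(c1)C=CC(C)(C)O2)CC(=O)N(C)OC | intermediate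
15 | lithium (2S)-2-(2,2-dimethyl-2H-chromen-6-yl)-6-lithio-4-[methoxy(methyl)amino]-7-(methoxymethoxy)chroman-4-olate (lithium hemiaminal, not isolated) | [Li]c1cc2c(cc1OCOC)O[C@H](c1ccc3c(c1)C=CC(C)(C)O3)CC2(O[Li])N(C)OC | intermediate
16 | lithium (2S)-2-(2,2-dimethyl-2H-chromen-6-yl)-4-[methoxy(methyl)amino]-7-(methoxymethoxy)-6-(3-methylbut-2-en-1-yl)chroman-4-olate (prenylated lithium hemiaminal, not isolated) | CC(C)=CCc1cc2c(cc1OCOC)O[C@H](c1ccc3c(c1)C=CC(C)(C)O3)CC2(O[Li])N(C)OC | intermediate
17 | (2S)-2-(2,2-dimethyl-2H-chromen-6-yl)-7-(methoxymethoxy)-6-(3-methylbut-2-en-1-yl)-2,3-dihydro-4H-chromen-4-one | CC(C)=CCc1cc2c(cc1OCOC)O[C@H](c1ccc3c(c1)C=CC(C)(C)O3)CC2=O | intermediate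
18 | Dinklagin A, (2S)-2-(2,2-dimethyl-2H-chromen-6-yl)-7-hydroxy-6-(3-methylbut-2-en-1-yl)-2,3-dihydro-4H-chromen-4-one | CC(C)=CCc1cc2c(cc1O)O[C@H](c1ccc3c(c1)C=CC(C)(C)O3)CC2=O | target

**Step count and risks**

Total steps: 9. Longest linear sequence: 8 (steps 1 to 5, then 7, 8 and 9); step 6 is the one-step side branch.

Risk 1, step 8 (key step). The C6 carbanion may be protonated before it is allylated, by proton transfer from the α-CH2 of amide that has not yet cyclised (which also opens an E1cB loss of the aryloxide), or it may attack the tertiary end of the allyl bromide. The fallback sets out from 12 and comes back to the route at 17. The exchange and cyclisation are kept, but 15 is quenched at −78 °C with iodine, a trap that needs no copper and reacts faster than any proton source present. After the acetic acid quench this should give (2S)-2-(2,2-dimethyl-2H-chromen-6-yl)-6-iodo-7-(methoxymethoxy)-2,3-dihydro-4H-chromen-4-one F1. The prenyl group is then brought in by Stille coupling of F1 with tributyl(3-methylbut-2-en-1-yl)stannane (Pd(PPh3)4, DMF, 80 °C, no base, so C2 is not at risk), which should give 17.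

Risk 2, step 7. The oxyphosphonium intermediate may ionise at the benzylic carbon that carries the para-oxygenated ring B (partial loss of configuration), and E1cB-type dehydration toward the cinnamamide may compete. The fallback sets out from 2 and 11, with commercial 4-hydroxybenzaldehyde in place of 1, and comes back to the route at 12.
- O-alkylation with 2 as in step 1 should give 4-[(2-methylbut-3-yn-2-yl)oxy]benzaldehyde F2, and heating as in step 2 should give 2,2-dimethyl-2H-chromene-6-carbaldehyde F3.
- Ethynylmagnesium bromide (THF, 0 °C) should give racemic 1-(2,2-dimethyl-2H-chromen-6-yl)prop-2-yn-1-ol F4, which is acetylated (Ac2O, Et3N, DMAP) to racemic 1-(2,2-dimethyl-2H-chromen-6-yl)prop-2-yn-1-yl acetate F5.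
- Copper-catalysed asymmetric propargylic etherification with 11 (CuOTf·0.5C6H6, the pybox ligand enantiomer that gives the S ether, i-Pr2NEt, MeOH, −20 °C) should convert both enantiomers of F5, through a common copper allenylidene, into 1,5-dibromo-2-{[(1S)-1-(2,2-dimethyl-2H-chromen-6-yl)prop-2-yn-1-yl]oxy}-4-(methoxymethoxy)benzene F6. No substitution at a preformed stereocentre is involved.
- Rhodium-catalysed oxygenative amidation of the terminal alkyne ([Rh(cod)Cl]2, P(4-FC6H4)3, 4-picoline N-oxide, MeNHOMe, MeCN, 60 °C; alkyne to vinylidene to ketene to amide) should then give 12.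

Risk 3, step 9. The acid may promote addition of the freed C7 hydroxyl to the neighbouring prenyl alkene (closure of a dimethylchroman ring) and addition of methanol to the ring D alkene. The fallback sets out from 9 and 10 and comes back to the route at 18. Mitsunobu etherification of 9 with an excess of unprotected 10 (conditions of step 7) should give (3S)-3-(2,4-dibromo-5-hydroxyphenoxy)-3-(2,2-dimethyl-2H-chromen-6-yl)-N-methoxy-N-methylpropanamide F7. The phenol is deprotonated with MeLi (1 equiv); the exchange, cyclisation, copper-catalysed allylation with 13 and acetic acid quench of step 8 (with −78 → −40 °C allowed for the bromide next to the lithium phenoxide) should then give 18 directly, so that no acid-labile protecting group has to be removed.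

Further compounds
F1 | step 8 | (2S)-2-(2,2-dimethyl-2H-chromen-6-yl)-6-iodo-7-(methoxymethoxy)-2,3-dihydro-4H-chromen-4-one | Ic1cc2c(cc1OCOC)O[C@H](c1ccc3c(c1)C=CC(C)(C)O3)CC2=O
F2 | step 7 | 4-[(2-methylbut-3-yn-2-yl)oxy]benzaldehyde | O=Cc1ccc(OC(C)(C)C#C)cc1
F3 | step 7 | 2,2-dimethyl-2H-chromene-6-carbaldehyde | O=Cc1ccc2c(c1)C=CC(C)(C)O2
F4 | step 7 | racemic 1-(2,2-dimethyl-2H-chromen-6-yl)prop-2-yn-1-ol | OC(C#C)c1ccc2c(c1)C=CC(C)(C)O2
F5 | step 7 | racemic 1-(2,2-dimethyl-2H-chromen-6-yl)prop-2-yn-1-yl acetate | CC(=O)OC(C#C)c1ccc2c(c1)C=CC(C)(C)O2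
F6 | step 7 | 1,5-dibromo-2-{[(1S)-1-(2,2-dimethyl-2H-chromen-6-yl)prop-2-yn-1-yl]oxy}-4-(methoxymethoxy)benzene | COCOc1cc(O[C@H](c2ccc3c(c2)C=CC(C)(C)O3)C#C)c(Br)cc1Br
F7 | step 9 | (3S)-3-(2,4-dibromo-5-hydroxyphenoxy)-3-(2,2-dimethyl-2H-chromen-6-yl)-N-methoxy-N-methylpropanamide | Oc1cc(O[C@H](c2ccc3c(c2)C=CC(C)(C)O3)CC(=O)N(C)OC)c(Br)cc1Br
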